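**Retrosynthetic overview**

1. The target is the C20-aldehyde gibberellin 3β,13-dihydroxy-20-oxogibberell-16-ene-7,19-dioic acid. Its C20 aldehyde and C19 acid are unmasked last from a cyclic 19,20-lactol methyl ether (an acylal), together with cleavage of a C7 2-(trimethylsilyl)ethyl ester.
2. Key disconnection: the C19–O–C20 acylal C–O bond. C20 enters on oxygen, by O-alkoxymethylation of the C19 carboxylate with MeOCH2Cl, already at the aldehyde oxidation level.
3. That oxygen tether then delivers C20 to C10 from the α face by radical 6-exo closure onto a Δ1(10) alkene, which sets C10 and saturates C1. A C10–C20 bond is unavoidable for this target; the C–O bond is what makes it stereospecific.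
4. The Δ1(10) 19-acid comes from reductive opening of the allylic 19,10-lactone of gibberellic acid, protected at C7.
5. Rings A–D and seven of the eight stereocentres come intact from gibberellic acid. The only ring formed is the temporary 19,20-acylal ring (step 4), opened again in step 5.

Assumption: gibberellic acid, a bulk fermentation product sold cheaply as a plant growth regulator, is taken as the commercial starting material, and the target is treated as the open aldehyde–diacid tautomer (in equilibrium with its 19,20-lactol).

**Route**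

Step 1
Reactants: 1 gibberellic acid; 2 2-(trimethylsilyl)ethanol
Product: 3 gibberellic acid 7-[2-(trimethylsilyl)ethyl] ester
Conditions: N,N'-dicyclohexylcarbodiimide (1.2 equiv), 4-(dimethylamino)pyridine (0.1 equiv), 2 (3 equiv), THF–CH2Cl2, 0 °C → rt
Reagents that add atoms: 2-(trimethylsilyl)ethanol, C[Si](C)(C)CCO
Why: Steglich esterification of the only carboxyl group (C7) with excess primary alcohol, which outcompetes the hindered 3β- and tertiary 13-hydroxyls; it masks C7 so that only C19 can later carry the one-carbon tether, and no stereocentre is involved.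

Step 2
Reactants: 3 gibberellic acid 7-[2-(trimethylsilyl)ethyl] ester
Product: 4 3β,13-dihydroxy-20-norgibberella-1(10),16-diene-7,19-dioic acid 7-[2-(trimethylsilyl)ethyl] ester (free 19-acid)
Conditions: Li (2.2 equiv), NH3(l)–THF, −78 °C, 10 min; isoprene, then NH4Cl; work-up at pH 4–5
Reagents that add atoms: none
Why: Dissolving-metal reductive cleavage of the allylic lactone C10–O bond expels the C19 carboxylate, and the allyl anion is protonated at the less substituted terminus C2 to give the more substituted Δ1(10) alkene; C10 is deliberately made trigonal (re-set in step 4), while the isolated 16-ene, the alkoxides and, with limiting lithium at −78 °C, the alkyl ester are left alone.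

Step 3
Reactants: 4 Δ1(10) 19-acid 7-[2-(trimethylsilyl)ethyl] ester; 5 chloromethyl methyl ether
Product: 6 19-(methoxymethyl) 7-[2-(trimethylsilyl)ethyl] 3β,13-dihydroxy-20-norgibberella-1(10),16-diene-7,19-dioate
Conditions: MeOCH2Cl (1.2 equiv), iPr2NEt (1.5 equiv), CH2Cl2, 0 °C, 1 h
Reagents that add atoms: chloromethyl methyl ether, COCCl
Why: Carboxylate O-alkoxymethylation (SN1-like alkylation by the α-chloro ether) forms the C19–O–C20 bond that brings C20 into the molecule at the aldehyde oxidation level on the α face; the hindered 3β- and 13-hydroxyls react far more slowly at 0 °C with 1.2 equiv, and no stereocentre is touched.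

Step 4
Reactants: 6 19-(methoxymethyl) 7-[2-(trimethylsilyl)ethyl] diester
Product: 7 3β,13-dihydroxy-20-methoxygibberell-16-ene-7,19-dioic acid 19,20-lactone 7-[2-(trimethylsilyl)ethyl] ester (the 19,20-lactol methyl ether of the target skeleton, C20 on the α face of C10, both C20 epimers)
Conditions: Ir[dF(CF3)ppy]2(dtbbpy)PF6 (2 mol%), 3-acetoxyquinuclidine (10 mol%), 2,4,6-triisopropylbenzenethiol (10 mol%), degassed MeCN (0.02 M), 450 nm LEDs, 25 °C
Reagents that add atoms: none
Why: Proposed new method: photocatalytic hydrogen-atom-transfer cycloisomerisation of a methoxymethyl ester onto an unactivated trisubstituted alkene — the excited iridium photocatalyst oxidises the quinuclidine, whose aminium radical cation abstracts the most hydridic C–H of 6 (O–CH2–O of the acylal); the nucleophilic acyloxy(methoxy)methyl radical, held on the α face by the axial C19 carboxyl 1,3-diaxial to the C10 p-orbital, closes 6-exo through the same chair-like bridged array as the natural 19,20-δ-lactones, forming C10–C20 and the quaternary C10 stereocentre with C20 α (the only face the tether reaches); the secondary C1 radical then takes H from the thiol, and the thiyl radical is reduced by the reduced photocatalyst and reprotonated, so the cycle is redox-neutral and C20 stays at the aldehyde oxidation level; the closest known reaction types are quinuclidine/iridium photoredox HAT alkylation of ethers and acetals with electron-poor alkenes and thiol-catalysed radical-chain cyclisation of unsaturated acetals (Ueno–Stork-like α-oxy radical closure), whereas an acylal C–H as radical source and closure through an ester tether onto an unactivated alkene to make a quaternary centre have not been shown.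

Step 5
Reactants: 7 19,20-lactol methyl ether 7-[2-(trimethylsilyl)ethyl] ester
Product: 9 3β,13-dihydroxy-20-oxogibberell-16-ene-7,19-dioic acid (the target), via C7-carboxylate methyl acylal 8 (not isolated)
Conditions: Bu4NF (3 equiv), THF, 0 °C → rt; then 1 M aq. HCl to pH 1–2, rt, 2 h
Reagents that add atoms: water, O
Why: Fluoride attack at silicon fragments the 2-(trimethylsilyl)ethyl ester (β-elimination to ethylene and Me3SiF) to free the C7 carboxylate, then acid-catalysed acylal hydrolysis (ring-opening ionisation to the methoxy-oxocarbenium ion, water capture, loss of methanol) releases the C19 acid and the non-enolisable C20 aldehyde and erases the C20 acetal centre; pH 1–2 at room temperature should be tolerated by the 13-hydroxy-16-ene unit.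

**Compound list**

1 | gibberellic acid: 3β,13-dihydroxy-1,16-diene, 19→10 γ-lactone on the α face, 4β-methyl, 5β-H, 6β-CO2H, 9β-H | C=C1C[C@]23C[C@@]1(O)CC[C@H]2[C@]1(OC4=O)C=C[C@H](O)[C@]4(C)[C@H]1[C@@H]3C(=O)O | starting material
2 | 2-(trimethylsilyl)ethanol | C[Si](C)(C)CCO | starting material
3 | gibberellic acid 7-[2-(trimethylsilyl)ethyl] ester (all stereocentres as in 1) | C=C1C[C@]23C[C@@]1(O)CC[C@H]2[C@]1(OC4=O)C=C[C@H](O)[C@]4(C)[C@H]1[C@@H]3C(=O)OCC[Si](C)(C)C | intermediate
4 | 3β,13-dihydroxy-20-norgibberella-1(10),16-diene-7,19-dioic acid 7-[2-(trimethylsilyl)ethyl] ester (4α-CO2H free, C10 trigonal, other centres as in 1) | C=C1C[C@]23C[C@@]1(O)CC[C@H]2C1=CC[C@H](O)[C@@](C)(C(=O)O)[C@H]1[C@@H]3C(=O)OCC[Si](C)(C)C | intermediate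
5 | chloromethyl methyl ether | COCCl | starting material
6 | 19-(methoxymethyl) 7-[2-(trimethylsilyl)ethyl] 3β,13-dihydroxy-20-norgibberella-1(10),16-diene-7,19-dioate | C=C1C[C@]23C[C@@]1(O)CC[C@H]2C1=CC[C@H](O)[C@@](C)(C(=O)OCOC)[C@H]1[C@@H]3C(=O)OCC[Si](C)(C)C | intermediate
7 | 3β,13-dihydroxy-20-methoxygibberell-16-ene-7,19-dioic acid 19,20-lactone 7-[2-(trimethylsilyl)ethyl] ester (C20 α on C10; both C20 epimers) | C=C1C[C@]23C[C@@]1(O)CC[C@H]2[C@]1(C4OC)CC[C@H](O)[C@@](C)(C(=O)O4)[C@H]1[C@@H]3C(=O)OCC[Si](C)(C)C | intermediate
8 | 3β,13-dihydroxy-20-methoxygibberell-16-ene-7,19-dioic acid 19,20-lactone (free C7 carboxyl, present as its tetrabutylammonium carboxylate; both C20 epimers) | C=C1C[C@]23C[C@@]1(O)CC[C@H]2[C@]1(C4OC)CC[C@H](O)[C@@](C)(C(=O)O4)[C@H]1[C@@H]3C(=O)O | intermediate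
9 | 3β,13-dihydroxy-20-oxogibberell-16-ene-7,19-dioic acid (10α-CHO, 4α-CO2H, 4β-CH3, 6β-CO2H) | C=C1C[C@]23C[C@@]1(O)CC[C@H]2[C@]1(C=O)CC[C@H](O)[C@@](C)(C(=O)O)[C@H]1[C@@H]3C(=O)O | target

**Step count and risks**

Total step count: 5. Longest linear sequence: 5 steps (1 → 3 → 4 → 6 → 7 → 9).

Steps most likely to fail:

Step 4 (the proposed new method). The risks are:
- hydrogen abstraction at other sites (the C3 carbinol C–H, which could epimerise C3, or allylic C–H);
- slow closure because the ester must reach its s-cis conformer;
- 7-endo attack at C1 instead of 6-exo attack at C10.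

Fallback with known chemistry, setting out from 4 and coming back at 7: 4 is O-alkylated with chloromethyl phenyl sulfide (Cs2CO3, NaI cat., DMF) to give the 19-(phenylthio)methyl ester F1. N-Chlorosuccinimide (CH2Cl2, −20 °C) converts the sulfide into the α-chloro sulfide, the 19-[chloro(phenylthio)methyl] ester F2. Slow addition of Bu3SnH with azobisisobutyronitrile (benzene, 80 °C) generates the tethered radical site-specifically by chlorine abstraction and closes it 6-exo onto C10 to give the 20-phenylthio 19,20-lactone F3. Silver-promoted methanolysis (AgOSO2CF3, MeOH, 2,6-di-tert-butylpyridine, CH2Cl2) exchanges SPh for OMe and gives 7.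

Step 2. The risks are partial reduction of the C7 ester by lithium in ammonia and protonation of the allyl anion at C10 instead of C2. The fallback answers the first of these, setting out from 1 and coming back at 4: gibberellic acid itself is reduced (Li, NH3–THF, −33 °C), where the carboxylate is inert, to give the Δ1(10) diacid, 3β,13-dihydroxy-20-norgibberella-1(10),16-diene-7,19-dioic acid F4. The less hindered C7 carboxyl is then esterified selectively with 2 (N,N'-dicyclohexylcarbodiimide 1.05 equiv, 4-(dimethylamino)pyridine, CH2Cl2, 0 °C), the axial neopentyl C19 carboxyl being acylated far more slowly, to give 4.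

Step 5. The risks are damage by basic fluoride to the acylal or aldehyde, and acid-induced rearrangement of the 13-hydroxy-16-ene unit. Fallback, setting out from 7 and coming back at 9: the acylal is hydrolysed first under weak acid (pyridinium p-toluenesulfonate, acetone–H2O, 40 °C) and the lactol/aldehyde is isolated as 3β,13-dihydroxy-20-oxogibberell-16-ene-7,19-dioic acid 7-[2-(trimethylsilyl)ethyl] ester F5. The ester is then cleaved with anhydrous, non-basic fluoride (tris(dimethylamino)sulfonium difluorotrimethylsilicate, DMF, 0 °C) to give 9.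

**Further compounds**

F1 | step 4 | 19-[(phenylthio)methyl] 7-[2-(trimethylsilyl)ethyl] 3β,13-dihydroxy-20-norgibberella-1(10),16-diene-7,19-dioate | C=C1C[C@]23C[C@@]1(O)CC[C@H]2C1=CC[C@H](O)[C@@](C)(C(=O)OCSc5ccccc5)[C@H]1[C@@H]3C(=O)OCC[Si](C)(C)C
F2 | step 4 | 19-[chloro(phenylthio)methyl] 7-[2-(trimethylsilyl)ethyl] 3β,13-dihydroxy-20-norgibberella-1(10),16-diene-7,19-dioate (both epimers at the chlorinated carbon) | C=C1C[C@]23C[C@@]1(O)CC[C@H]2C1=CC[C@H](O)[C@@](C)(C(=O)OC(Cl)Sc5ccccc5)[C@H]1[C@@H]3C(=O)OCC[Si](C)(C)C
F3 | step 4 | 3β,13-dihydroxy-20-(phenylthio)gibberell-16-ene-7,19-dioic acid 19,20-lactone 7-[2-(trimethylsilyl)ethyl] ester (C20 α on C10; both C20 epimers) | C=C1C[C@]23C[C@@]1(O)CC[C@H]2[C@]1(C4Sc5ccccc5)CC[C@H](O)[C@@](C)(C(=O)O4)[C@H]1[C@@H]3C(=O)OCC[Si](C)(C)C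
F4 | step 2 | 3β,13-dihydroxy-20-norgibberella-1(10),16-diene-7,19-dioic acid | C=C1C[C@]23C[C@@]1(O)CC[C@H]2C1=CC[C@H](O)[C@@](C)(C(=O)O)[C@H]1[C@@H]3C(=O)O
F5 | step 5 | 3β,13-dihydroxy-20-oxogibberell-16-ene-7,19-dioic acid 7-[2-(trimethylsilyl)ethyl] ester (open aldehyde form of the lactol) | C=C1C[C@]23C[C@@]1(O)CC[C@H]2[C@]1(C=O)CC[C@H](O)[C@@](C)(C(=O)O)[C@H]1[C@@H]3C(=O)OCC[Si](C)(C)C
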